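Starting material has two takers. Partner turns it into target and second substrate turns it into cross product, and both work at once.

| flask | starting material | partner | second substrate | remark | time |
|---|---|---|---|---|---|
| Thursday's | 2 mM | 1.9 mM | 10 mM | run made earlier |  |
| Friday's | 1 mM | 1.9 mM | 10 mM | run made earlier |  |
| Monday's | 4 mM | 1.9 mM | 10 mM | run made earlier |  |
| Wednesday's | 2 mM | 1.9 mM | 20 mM | run made earlier |  |
| eta | 2.0 mM | 1.90 mM | 10.0 mM | everything together at the start | 10 min |
| zeta | 2.0 mM | 1.90 mM (fed, over 6.0 min) | 10.0 mM | all else is in the flask from the start; the feed brings no volume worth counting | 10 min |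
| gamma | 2.0 mM | 1.90 mM (in portions, 3, over 6.0 min) | 10.0 mM | first portion at the start, last at 6.0 min | 10 min |
| alpha | 2.0 mM (fed, over 6.0 min) | 1.90 mM | 10.0 mM | all else is in the flask from the start; the feed brings no volume worth counting | 10 min |

- Thursday's (time / min: target / %, cross product / %, starting material / %): 0.833: 37, 52, 14; 2.50: 40, 58, 4; 5.00: 37, 62, 0; 8.00: 36, 60, 0; 10.0: 36, 63, 1
- Friday's (time / min: target / %, cross product / %, starting material / %): 0.667: 38, 50, 17; 1.33: 41, 55, 2; 2.50: 39, 56, 0; 4.00: 43, 59, 0; 8.00: 42, 60, 0
- Monday's (time / min: target / %, cross product / %, starting material / %): 1.50: 33, 60, 10; 3.00: 29, 63, 4; 5.00: 29, 70, 1; 6.00: 32, 66, 3; 8.00: 31, 69, 2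
- Wednesday's (time / min: target / %, cross product / %, starting material / %): 0.667: 25, 67, 5; 1.33: 26, 68, 3; 2.50: 22, 72, 2; 4.00: 25, 76, 3; 8.00: 25, 71, 0

(each reading ± 2 percentage points)

- the flask with the highest share of target in target plus cross product ("all alike" if they lie within 1.5 percentage points) (eta / zeta / gamma / alpha / all alike)
- share of target in target plus cross product at the end, eta
- share of target in target plus cross product at the end, zeta
- share of target in target plus cross product at the end, gamma
- share of target in target plus cross product at the end, alpha

- what was read earlier has a scatter of 2 percentage points, one standard deviation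

At any moment the fraction f of fresh product that is target follows from the two concentrations and the selectivity factor S, the rate per unit partner over the rate per unit second substrate:

f = S·c(partner) / [S·c(partner) + c(second substrate)]

S = ln[c(partner) at start / c(partner) at end] / ln[c(second substrate) at start / c(second substrate) at end]

This reckoning is my own, and it counts partner and second substrate as spent on starting material alone. Thursday's last reading gives S = 3.54, and eta opens at 0.190 in the partner ratio ρ, c(partner) over c(second substrate), so eta opens at f = 40.2%. Friday's reading gives 4.04 and Monday's 3.27, lower at the larger charge, which hints that partner may also be leaving by some unread path.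

Thursday's first reading gives starting material an opening time constant near 0.424 min; the decay slows as partner and second substrate fall, but Thursday's reading at 5.00 min already stands at 0%, within its scatter, so eta needs no attention before the asked time of 10 min. Alpha must not be read as eta, because its feed lasts 6.0 min, longer than that constant, and late starting material meets whatever ratio then stands. I therefore put alpha below eta.

The forecast differs. It names alpha highest at 40%, with eta 38%, zeta 7% and gamma 17%, holding that “timing cancels in the simple model”.

    starting material + partner → target (k = 19.0 L mol⁻¹ s⁻¹)
    second substrate + partner → second product (k = 2.30 L mol⁻¹ s⁻¹)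
    starting material + second substrate → cross product (k = 3.50 L mol⁻¹ s⁻¹)
    2 second substrate → homo dimer (k = 0.660 L mol⁻¹ s⁻¹)
    partner ⇌ dormant form (K = 0.340, k = 0.170 s⁻¹)

The flasks end at 37.7% in eta, 9.89% in zeta, 16.9% in gamma and 27.5% in alpha, so eta leads. In alpha at 6.00 min, partner stood at 2.02% of its charge and second substrate at 11.3%, with second product at 1.42 mM and homo dimer at 3.27 mM beside them, which puts ρ at 0.0340, lower than eta's opening value, and f, with S as the ratio of the rate constants of the target and cross product steps, 5.43, at 15.6%. By 10.0 min, target had moved from 21.3% to 23.1% and cross product from 45.0% to 60.9%. Gamma's first portion of partner opens that flask at ρ = 0.0633, a third of eta's opening value, with f = 25.6% at that start, and gamma ends at 16.9%.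

The numbers in the tables come from a simulation on assumed constants; noise was put on by code.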